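**Retrosynthetic overview**
1. Polymatin A (22) comes from macrocyclic alcohol 19 by O8‑angeloylation and then removal of the O9 2‑naphthylmethyl (NAP) group.
2. Key step, C7–C8 bond: an intramolecular, SnCl4‑chelation‑controlled vinylogous Hosomi–Sakurai reaction of a 3‑(Me3SiCH2)butenolide on an α‑alkoxy aldehyde. It closes the ten‑membered ring, sets C7 and C8, and releases the α‑methylene lactone. The usual C6–C7 Barbier/NHK lactone‑forming closure and RCM are deliberately avoided.
3. The butenolide comes from an enal by catalytic asymmetric propiolate addition (sets C6), syn‑hydrostannation with lactonisation, Sn→I exchange and Negishi coupling.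
4. The C1=C10 enoate and C9 come from aldol/elimination of a Noyori‑derived β‑alkoxy ester on the aldehyde cut from geranyl acetate, which supplies C1–C6, C15 and the 4E alkene.
5. Ring order: γ‑lactone first (step 10), ten‑membered carbocycle last (step 14).

Assumptions: germacrane numbering is used, so the target is 6R,7S,8S,9S, with C1=C10 E by CIP (ring‑cis), C4=C5 E, and a Z angelate. (S,S)‑ProPhenol is assumed to deliver the alkyne to the Si face of enal 11; if the sense is opposite, use the antipodal ligand.

**Step 1**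
Reactants: 1 geranyl acetate
Product: 2 6,7‑epoxygeranyl acetate (racemic epoxide)
Conditions: mCPBA (1.0 equiv), NaHCO3, CH2Cl2, 0 °C
Reagents that add atoms: mCPBA, O=C(OO)c1cccc(Cl)c1
Why: Prilezhaev epoxidation; the remote trisubstituted alkene is more electron‑rich than the alkene deactivated by the allylic acetate, and the epoxide stereocentre is destroyed in step 2.

**Step 2**
Reactants: 2
Product: 3 (2E)‑3‑methyl‑6‑oxohex‑2‑en‑1‑yl acetate (C1 aldehyde)
Conditions: H5IO6, THF/Et2O, 0 °C
Reagents that add atoms: periodic acid/water, OI(=O)(O)(O)(O)O and O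
Why: Epoxide hydrolysis followed by Malaprade glycol cleavage removes acetone; the E C4=C5 alkene and the acetate are untouched.

**Step 3**
Reactants: 4 methyl 4,4‑dimethoxy‑3‑oxobutanoate
Product: 5 methyl (3S)‑3‑hydroxy‑4,4‑dimethoxybutanoate
Conditions: RuCl2[(R)‑BINAP] (0.2 mol %), H2 (80 bar), MeOH, 50 °C
Reagents that add atoms: none
Why: Noyori asymmetric hydrogenation of a β‑keto ester sets C9; the facial sense follows that for 4‑chloro/4‑alkoxyacetoacetates, and the label is S because CH(OMe)2 outranks CH2CO2Me.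

**Step 4**
Reactants: 5; 6 2‑(bromomethyl)naphthalene
Product: 7 methyl (3S)‑4,4‑dimethoxy‑3‑(2‑naphthylmethoxy)butanoate
Conditions: Ag2O, 4 Å MS, CH2Cl2, rt, dark
Reagents that add atoms: 2‑(bromomethyl)naphthalene, BrCc1ccc2ccccc2c1
Why: Ag2O‑promoted Williamson etherification is non‑basic, so there is no retro‑aldol or β‑elimination; NAP chelates like benzyl, tolerates acid and SnCl4, and is removed with DDQ.

**Step 5**
Reactants: 7; 3
Product: 8 aldol adduct (mixture at C1 and C10, C9 S)
Conditions: LDA, THF, –78 °C, 10 min; add 3; AcOH quench at –78 °C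
Reagents that add atoms: none beyond 3 and 7
Why: Lithium‑enolate aldol addition; the aldehyde reacts faster than the acetate, short cold enolisation limits β‑alkoxide loss, and the two new centres are removed in step 6.

**Step 6**
Reactants: 8
Product: 9 (2E,6E)‑dienoate
Conditions: MsCl, Et3N, CH2Cl2, 0 °C; then DBU, rt
Reagents that add atoms: none
Why: Mesylation then E1cB elimination; mesylate leaves far faster than the β‑ONAP group, and the preferred tiglate‑type isomer (chain trans to CO2Me) is the ring‑cis C1=C10 geometry of the target. Any minor Z isomer is removed by chromatography.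

**Step 7**
Reactants: 9
Product: 10 allylic alcohol
Conditions: K2CO3 (0.3 equiv), MeOH, 0 °C
Reagents that add atoms: none
Why: Zemplén‑type transesterification removes only the acetate; exchange at the methyl esters is degenerate.

**Step 8**
Reactants: 10
Product: 11 (E)‑enal (C6 aldehyde)
Conditions: activated MnO2, CH2Cl2, rt
Reagents that add atoms: none
Why: Selective allylic oxidation under neutral conditions, with no E/Z erosion and no effect on the NAP ether or acetal.

**Step 9**
Reactants: 11; 12 methyl propiolate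
Product: 13 (6R)‑γ‑hydroxy ynoate
Conditions: (S,S)‑ProPhenol (20 mol %), Me2Zn (3 equiv), Ph3PO (40 mol %), toluene, 4 °C
Reagents that add atoms: methyl propiolate, C#CC(=O)OC
Why: Zn–ProPhenol catalytic asymmetric alkynylation of an enal sets C6 (R) under catalyst control; the esters, acetal and NAP ether are inert to the alkynylzinc.

**Step 10**
Reactants: 13
Product: 14 (5R)‑3‑(tributylstannyl)butenolide (first ring)
Conditions: Bu3SnH, Pd(PPh3)4 (2 mol %), THF, 0 °C to rt; then cat. PPTS
Reagents that add atoms: tributyltin hydride, CCCC[SnH](CCCC)CCCC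
Why: Pd‑catalysed syn‑hydrostannation of an ynoate places tin α to the ester and puts the carbinol cis to CO2Me, so lactonisation (loss of MeOH) follows; C6 is not touched.

**Step 11**
Reactants: 14
Product: 15 3‑iodobutenolide
Conditions: I2, CH2Cl2, 0 °C
Reagents that add atoms: iodine, II
Why: Base‑free ipso iododestannylation is much faster than any reaction of I2 with the other alkenes.

**Step 12**
Reactants: 15; 16 (trimethylsilyl)methylmagnesium chloride
Product: 17 3‑[(trimethylsilyl)methyl]butenolide
Conditions: 16 + ZnCl2 (gives Me3SiCH2ZnCl); Pd(PPh3)4 (5 mol %), THF, rt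
Reagents that add atoms: (trimethylsilyl)methylmagnesium chloride, C[Si](C)(C)C[Mg]Cl
Why: Negishi coupling of an alkylzinc with no β‑hydrogens installs the allylsilane; the organozinc is non‑basic, so the acidic C6–H is not epimerised and the esters survive.

**Step 13**
Reactants: 17
Product: 18 α‑(NAP‑oxy) aldehyde (C8)
Conditions: TFA/H2O/CH2Cl2 (1:1:8), 0 °C; used crude at once
Reagents that add atoms: water, O
Why: Acid‑catalysed acetal hydrolysis; NAP and the electron‑poor allylsilane tolerate dilute TFA, and cold, brief handling protects C9, which is α to the aldehyde and allylic.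

**Step 14 (key step)**
Reactants: 18
Product: 19 macrocyclic 8‑hydroxy‑9‑ONAP melampolide with the α‑methylene lactone (6R,7R,8S,9S; same spatial arrangement as the target, with C7 labelled R only because of CIP priorities)
Conditions: syringe‑pump addition of 18 to SnCl4 (1.05 equiv) and 2,6‑di‑tert‑butylpyridine, CH2Cl2, –78 °C (final about 1 mM); aq NaHCO3 quench
Reagents that add atoms: none
Why: Proposed new method: SnCl4 locks O8 and O9 in a five‑membered chelate, so C7 (the γ‑carbon of the allylsilane) attacks C8 anti to C10, giving the Cram‑chelate 8,9‑syn product. The β‑silyl cation then loses Me3Si to give the exocyclic methylene. Only the butenolide face anti to C5 lets the E C4=C5 tether reach C7, which enforces the trans 6,7‑fusion, and the open antiperiplanar transition state favours the same 7,8 relationship, so all three controls are matched. The closest known reactions are Lewis‑acid Hosomi–Sakurai cyclisations of β‑(alkoxycarbonyl)allylsilane aldehydes (5–8‑membered rings) and chelation‑controlled allylsilane additions to α‑benzyloxy aldehydes.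

**Step 15**
Reactants: 19; 20 angelic acid
Product: 21 8‑O‑angelate
Conditions: 20, 2,4,6‑trichlorobenzoyl chloride, Et3N, toluene, rt; then 19, 60 °C (no DMAP)
Reagents that add atoms: angelic acid, C/C=C(/C)C(=O)O
Why: Yamaguchi‑type mixed‑anhydride esterification without a nucleophilic catalyst avoids addition–elimination isomerisation to the tiglate; O8 is the only free hydroxyl, and 60 °C is below the temperature for Cope rearrangement of the 1,5‑diene.

**Step 16**
Reactants: 21
Product: 22 polymatin A
Conditions: DDQ, CH2Cl2/pH 7 buffer (10:1), 0 °C to rt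
Reagents that add atoms: none
Why: Oxidative cleavage of the NAP ether under neutral conditions leaves the angelate, both acrylate units and all four stereocentres intact.

**Compound list**

| No. | Name | SMILES | Role |
|---|---|---|---|
| 1 | geranyl acetate | `CC(=O)OC/C=C(\C)CCC=C(C)C` | starting material |
| 2 | 6,7‑epoxygeranyl acetate | `CC(=O)OC/C=C(\C)CCC1OC1(C)C` | intermediate |
| 3 | (2E)‑3‑methyl‑6‑oxohex‑2‑en‑1‑yl acetate | `CC(=O)OC/C=C(\C)CCC=O` | intermediate |
| 4 | methyl 4,4‑dimethoxy‑3‑oxobutanoate | `COC(OC)C(=O)CC(=O)OC` | starting material |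
| 5 | methyl (3S)‑3‑hydroxy‑4,4‑dimethoxybutanoate | `COC(=O)C[C@H](O)C(OC)OC` | intermediate |
| 6 | 2‑(bromomethyl)naphthalene | `BrCc1ccc2ccccc2c1` | starting material |
| 7 | methyl (3S)‑4,4‑dimethoxy‑3‑(2‑naphthylmethoxy)butanoate | `COC(=O)C[C@H](OCc1ccc2ccccc2c1)C(OC)OC` | intermediate |
| 8 | methyl (6E)‑8‑acetoxy‑2‑[(1S)‑2,2‑dimethoxy‑1‑(2‑naphthylmethoxy)ethyl]‑3‑hydroxy‑6‑methyloct‑6‑enoate (C2/C3 mixture) | `COC(=O)C(C(O)CC/C(C)=C/COC(C)=O)[C@H](OCc1ccc2ccccc2c1)C(OC)OC` | intermediate |
| 9 | methyl (2E,6E)‑8‑acetoxy‑2‑[(1S)‑2,2‑dimethoxy‑1‑(2‑naphthylmethoxy)ethyl]‑6‑methylocta‑2,6‑dienoate | `CC(=O)OC/C=C(\C)CC/C=C(/C(=O)OC)[C@H](OCc1ccc2ccccc2c1)C(OC)OC` | intermediate |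
| 10 | 8‑hydroxy analogue of 9 | `OC/C=C(\C)CC/C=C(/C(=O)OC)[C@H](OCc1ccc2ccccc2c1)C(OC)OC` | intermediate |
| 11 | 8‑oxo (enal) analogue of 9 | `O=C/C=C(\C)CC/C=C(/C(=O)OC)[C@H](OCc1ccc2ccccc2c1)C(OC)OC` | intermediate |
| 12 | methyl propiolate | `C#CC(=O)OC` | starting material |
| 13 | dimethyl (2E,6E,8R)‑2‑[(1S)‑2,2‑dimethoxy‑1‑(2‑naphthylmethoxy)ethyl]‑8‑hydroxy‑6‑methylundeca‑2,6‑dien‑9‑ynedioate | `COC(=O)C#C[C@H](O)/C=C(\C)CC/C=C(/C(=O)OC)[C@H](OCc1ccc2ccccc2c1)C(OC)OC` | intermediate |
| 14 | methyl (2E,6E)‑2‑[(1S)‑2,2‑dimethoxy‑1‑(2‑naphthylmethoxy)ethyl]‑6‑methyl‑7‑[(2R)‑5‑oxo‑4‑(tributylstannyl)‑2,5‑dihydrofuran‑2‑yl]hepta‑2,6‑dienoate | `O=C1O[C@H](/C=C(\C)CC/C=C(/C(=O)OC)[C@H](OCc2ccc3ccccc3c2)C(OC)OC)C=C1[Sn](CCCC)(CCCC)CCCC` | intermediate |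
| 15 | 4‑iodo analogue of 14 | `O=C1O[C@H](/C=C(\C)CC/C=C(/C(=O)OC)[C@H](OCc2ccc3ccccc3c2)C(OC)OC)C=C1I` | intermediate |
| 16 | (trimethylsilyl)methylmagnesium chloride | `C[Si](C)(C)C[Mg]Cl` | starting material |
| 17 | 4‑[(trimethylsilyl)methyl] analogue of 14 | `O=C1O[C@H](/C=C(\C)CC/C=C(/C(=O)OC)[C@H](OCc2ccc3ccccc3c2)C(OC)OC)C=C1C[Si](C)(C)C` | intermediate |
| 18 | methyl (2E,6E)‑6‑methyl‑2‑[(1S)‑1‑(2‑naphthylmethoxy)‑2‑oxoethyl]‑7‑{(2R)‑5‑oxo‑4‑[(trimethylsilyl)methyl]‑2,5‑dihydrofuran‑2‑yl}hepta‑2,6‑dienoate | `O=C1O[C@H](/C=C(\C)CC/C=C(/C(=O)OC)[C@H](OCc2ccc3ccccc3c2)C=O)C=C1C[Si](C)(C)C` | intermediate |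
| 19 | methyl (3aR,4S,5S,6E,10E,11aR)‑4‑hydroxy‑10‑methyl‑3‑methylidene‑5‑(2‑naphthylmethoxy)‑2‑oxo‑2,3,3a,4,5,8,9,11a‑octahydrocyclodeca[b]furan‑6‑carboxylate | `C=C1C(=O)O[C@@H]2/C=C(\C)CC/C=C(/C(=O)OC)[C@H](OCc3ccc4ccccc4c3)[C@@H](O)[C@@H]12` | intermediate |
| 20 | angelic acid, (2Z)‑2‑methylbut‑2‑enoic acid | `C/C=C(/C)C(=O)O` | starting material |
| 21 | 4‑O‑angelate of 19 (3aS,4S,5S,11aR) | `C=C1C(=O)O[C@@H]2/C=C(\C)CC/C=C(/C(=O)OC)[C@H](OCc3ccc4ccccc4c3)[C@@H](OC(=O)/C(C)=C\C)[C@@H]12` | intermediate |
| 22 | polymatin A, methyl (3aS,4S,5S,6E,10E,11aR)‑5‑hydroxy‑10‑methyl‑3‑methylidene‑4‑{[(2Z)‑2‑methylbut‑2‑enoyl]oxy}‑2‑oxo‑2,3,3a,4,5,8,9,11a‑octahydrocyclodeca[b]furan‑6‑carboxylate | `C=C1C(=O)O[C@@H]2/C=C(\C)CC/C=C(/C(=O)OC)[C@H](O)[C@@H](OC(=O)/C(C)=C\C)[C@@H]12` | target |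

**Step counts**
- Total steps: 16.
- Longest linear sequence: 14 (steps 1, 2 and 5–16, from geranyl acetate).

**Three steps most likely to fail, each with a fallback**
1. **Step 14.** The deactivated allylsilane may be too slow to close a strained ten‑membered ring, and Prins reaction, oligomerisation or Lewis‑acid damage could compete.
   Fallback: change from a polar to a radical closure.
   - Reduce 13 under Lindlar conditions to the unsubstituted butenolide and hydrolyse the acetal.
   - Close C7–C8 with SmI2/t‑BuOH by ketyl‑radical conjugate addition. The Sm(III) chelate to O9 sets C8 and the lactone C6 sets C7.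
   - Angeloylate, then install the methylene through the lactone enolate with Eschenmoser's salt followed by quaternisation/elimination.
2. **Step 5 (with step 6).** The β‑alkoxy ester enolate may eliminate, or the E/Z ratio of the enoate may be poor.
   Fallback: build the enoate from an alkyne instead.
   - Convert 3 to the terminal alkyne (Ohira–Bestmann).
   - Add it to 2,2‑dimethoxyacetaldehyde by catalytic asymmetric alkynylation (sets C9) and protect O9 as the NAP ether.
   - Carry out Pd‑catalysed syn‑hydrostannation (tin next to the carbinol carbon), treat with I2, then carbonylate with Pd/CO/MeOH. The C1=C10 geometry then follows from syn addition rather than from an elimination.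
3. **Step 15.** The hindered C8 alcohol may react slowly, or the angelate may isomerise to the tiglate.
   Fallback: deliver the ester during ring closure. Convert aldehyde 18 to its bis‑angelate acylal (angelic anhydride, catalytic Lewis acid) and run the Sakurai cyclisation on the derived acyloxocarbenium ion. This gives 21 directly with no separate acylation.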